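**Retrosynthetic overview**

1. Target ⇒ 3-methylbut-2-enoyl chloride + (4S,5S,8S,9S,10R,13R)-8,18-dihydroxylabdan-15-oic acid; the C18 alcohol comes from a C18 acid by borane reduction.
2. Key bond C8–C9, closing ring B last: SmI2 turns the C8 methyl ketone into a nucleophilic ketyl, which adds to C9, the β-carbon of a vinyl sulfone. The sulfone is removed in the same pot, so C8 and C9 are set with the whole side chain already attached.
3. C9=C11 by Horner–Wadsworth–Emmons olefination of a ring-A keto aldehyde with a sulfonyl phosphonate carrying C11–C15 and C13, made from methyl hydrogen (R)-3-methylglutarate.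
4. Ring A (C4, C5, C10) is taken from methyl dehydroabietate by oxidative removal of its rings B and C. Its ester carbon is read as C9 and the new tertiary acid as C18, which turns the natural-series ring into the ent-series ring of the target.
5. Ring order: ring A from the chiral pool, ring B by the ketyl closure.

Assumption: labdane numbering is used (C18 is the C4 substituent trans to the C10 methyl), and methyl dehydroabietate and methyl hydrogen (R)-3-methylglutarate are bought.

**Step 1**
Reactants: 1 methyl hydrogen (R)-3-methylglutarate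
Product: 2 methyl (3S)-4-iodo-3-methylbutanoate
Conditions: PhI(OAc)2 (0.6 equiv), I2 (0.6 equiv), cyclohexane, hν (tungsten lamp), reflux
Reagents that add atoms: iodine, II
Why: Suárez iododecarboxylation (Hunsdiecker-type radical chain through the acyl hypoiodite) replaces CO2H by iodine at a primary carbon; the C3 stereocentre is not involved and its descriptor changes from R to S only because CH2I outranks CH2CO2Me.

**Step 2**
Reactants: 2 methyl (3S)-4-iodo-3-methylbutanoate; 3 diethyl (phenylsulfonyl)methylphosphonate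
Product: 4 methyl (3S)-5-(diethoxyphosphoryl)-3-methyl-5-(phenylsulfonyl)pentanoate (both C5 epimers)
Conditions: NaH, DMF, 0 °C; then 2, 60 °C
Reagents that add atoms: none
Why: SN2 alkylation of the soft sulfonyl- and phosphoryl-stabilised carbanion by the primary iodide gives the olefination reagent that already carries C11–C15 and the C13 stereocentre; the new centre at the P/S-bearing carbon is irrelevant because that carbon ends as CH2.

**Step 3**
Reactants: 5 methyl dehydroabietate
Product: 6 (1S,2R,3R)-2-(2-carboxyethyl)-3-(methoxycarbonyl)-1,3-dimethylcyclohexane-1-carboxylic acid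
Conditions: RuCl3·xH2O (5 mol %), NaIO4 (16 equiv), CCl4/MeCN/H2O (2:2:3), rt, 48 h
Reagents that add atoms: NaIO4 (sodium metaperiodate; oxygen delivered through RuO4), [Na+].[O-]I(=O)(=O)=O
Why: RuO4 arene degradation (RuCl3/NaIO4 protocol) burns the trialkylbenzene ring and leaves each alkyl-bearing ring carbon as CO2H without touching a stereocentre, and because the two quaternary ring carbons now differ only as ester versus acid, reading the ester carbon as C9 and the new tertiary acid as C18 makes this ring the 4S,5S,10R ring A of the target; acid and heat are avoided from here on because the symmetric cyclic anhydride would erase that distinction.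

**Step 4**
Reactants: 6 (1S,2R,3R)-2-(2-carboxyethyl)-3-(methoxycarbonyl)-1,3-dimethylcyclohexane-1-carboxylic acid
Product: 8 (1S,2R,3R)-3-(methoxycarbonyl)-2-{3-[methoxy(methyl)amino]-3-oxopropyl}-1,3-dimethylcyclohexane-1-carboxylic acid, via acyl imidazolide 7 (not isolated)
Conditions: CDI (1.05 equiv), CH2Cl2, 0 °C to rt; then MeNH(OMe)·HCl (1.2 equiv), rt
Reagents that add atoms: N,O-dimethylhydroxylamine hydrochloride, CNOC.Cl; 1,1'-carbonyldiimidazole, O=C(n1ccnc1)n1ccnc1 (its atoms stay only in 7)
Why: CDI amidation (Weinreb amide formation) is selective because only the unhindered primary acid forms the acyl imidazolide at 0 °C, while the tertiary acid flanked by two substituted carbons stays free; no stereocentre is affected.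

**Step 5**
Reactants: 8 (1S,2R,3R)-3-(methoxycarbonyl)-2-{3-[methoxy(methyl)amino]-3-oxopropyl}-1,3-dimethylcyclohexane-1-carboxylic acid
Product: 10 (1S,2S,3R)-3-formyl-1,3-dimethyl-2-(3-oxobutyl)cyclohexane-1-carboxylic acid, via bromomagnesium hemiaminal 9 (not isolated)
Conditions: MeMgBr (2.3 equiv), THF, −20 to 0 °C; then i-Bu2AlH (1.6 equiv), −78 to −45 °C; MeOH, aq HCl
Reagents that add atoms: methylmagnesium bromide, C[Mg]Br
Why: Proposed new method: MeMgBr deprotonates the tertiary acid and adds once to the Weinreb amide to give the chelated tetrahedral adduct 9, which keeps the future ketone masked while i-Bu2AlH reduces the hindered methyl ester to its aluminium hemiacetal (stable at low temperature for such an ester), and acidic work-up releases methyl ketone and aldehyde together; the closest known reaction types are the Weinreb ketone synthesis, in situ protection of carbonyls as N,O-hemiaminal salts and the i-Bu2AlH ester-to-aldehyde reduction, and no stereocentre is involved.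

**Step 6**
Reactants: 10 (1S,2S,3R)-3-formyl-1,3-dimethyl-2-(3-oxobutyl)cyclohexane-1-carboxylic acid; 4 methyl (3S)-5-(diethoxyphosphoryl)-3-methyl-5-(phenylsulfonyl)pentanoate
Product: 11 (1S,2S,3R)-3-[(4S)-6-methoxy-4-methyl-6-oxo-2-(phenylsulfonyl)hex-1-en-1-yl]-1,3-dimethyl-2-(3-oxobutyl)cyclohexane-1-carboxylic acid (E/Z mixture)
Conditions: LiCl, DBU, MeCN, rt to 50 °C
Reagents that add atoms: none
Why: Horner–Wadsworth–Emmons olefination under Masamune–Roush conditions is aldehyde-selective and too weakly basic to enolise the methyl ketone, the α-branched sulfonylphosphonate should still reach the hindered aldehyde on warming, and the E/Z ratio does not matter because C9 and C11 both become sp3 in the next step.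

**Step 7**
Reactants: 11 (1S,2S,3R)-3-[(4S)-6-methoxy-4-methyl-6-oxo-2-(phenylsulfonyl)hex-1-en-1-yl]-1,3-dimethyl-2-(3-oxobutyl)cyclohexane-1-carboxylic acid
Product: 13 (4S,5S,8S,9S,10R,13R)-8-hydroxy-15-methoxy-15-oxolabdan-18-oic acid, via hydroxy sulfone 12 (not isolated)
Conditions: LiOt-Bu (1.0 equiv), THF; then SmI2 (8 equiv), HMPA (32 equiv), MeOH (20 equiv), THF, −78 °C to rt; aq HCl
Reagents that add atoms: none
Why: Proposed new method: SmI2/HMPA converts the ketone into a ketyl radical anion, so that C8 becomes a nucleophile and adds 6-exo to C9, the normally electrophilic β-carbon of the vinyl sulfone, through a chair transition state fused trans to ring A in which the sulfonyl-bearing C11 is equatorial (H9 axial, anti to the C10 methyl) and the bulky O–Sm(HMPA)n group is equatorial (C17 axial), giving 8S,9S, after which MeOH protonates the α-sulfonyl organosamarium faster than it can attack the ester and excess SmI2/HMPA at rt cleaves the C–S bond to leave C11 as CH2; the closest known reaction types are the SmI2 ketyl–olefin cyclisation onto enoates and vinyl sulfones and the SmI2/HMPA reductive desulfonylation of alkyl phenyl sulfones.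

**Step 8**
Reactants: 13 (4S,5S,8S,9S,10R,13R)-8-hydroxy-15-methoxy-15-oxolabdan-18-oic acid
Product: 15 (4S,5S,8S,9S,10R,13R)-8,18-dihydroxylabdan-15-oic acid, via diol methyl ester 14 (not isolated)
Conditions: BH3·THF (3 equiv), THF, 0 °C to rt; then MeOH, aq LiOH, rt; aq HCl to pH 3
Reagents that add atoms: lithium hydroxide, [Li+].[OH-]
Why: Chemoselective borane reduction (carboxylic acid far faster than ester) turns the hindered C18 acid into the primary alcohol while the C15 methyl ester and the tertiary alcohol survive, and the basic work-up is extended into a saponification of the unhindered methyl ester; no stereocentre is involved.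

**Step 9**
Reactants: 15 (4S,5S,8S,9S,10R,13R)-8,18-dihydroxylabdan-15-oic acid; 16 3-methylbut-2-enoyl chloride
Product: 17 (4S,5S,8S,9S,10R,13R)-8-hydroxy-18-[(3-methylbut-2-enoyl)oxy]labdan-15-oic acid (CNP0293742.1)
Conditions: 16 (2.5 equiv), pyridine, CH2Cl2, 0 °C to rt; then H2O
Reagents that add atoms: none
Why: Acylation with the acid chloride esterifies only the primary C18 alcohol (the hindered tertiary C8 alcohol is inert and the mixed anhydride formed at C15 is hydrolysed in the aqueous work-up), with pyridine rather than a stronger amine used to avoid deconjugation of the acyl group through its vinylketene.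

**Compound list**

1 | methyl hydrogen (R)-3-methylglutarate, (3R)-5-methoxy-3-methyl-5-oxopentanoic acid | OC(=O)C[C@@H](C)CC(=O)OC | starting material
2 | methyl (3S)-4-iodo-3-methylbutanoate | IC[C@@H](C)CC(=O)OC | intermediate
3 | diethyl (phenylsulfonyl)methylphosphonate | CCOP(=O)(OCC)CS(=O)(=O)c1ccccc1 | starting material
4 | methyl (3S)-5-(diethoxyphosphoryl)-3-methyl-5-(phenylsulfonyl)pentanoate, both C5 epimers | CCOP(=O)(OCC)C(S(=O)(=O)c1ccccc1)C[C@@H](C)CC(=O)OC | intermediate
5 | methyl dehydroabietate, methyl (4R,5R,10S)-abieta-8,11,13-trien-18-oate | CC(C)c1cc2c(cc1)[C@]3(CCC[C@@]([C@@H]3CC2)(C)C(=O)OC)C | starting material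
6 | (1S,2R,3R)-2-(2-carboxyethyl)-3-(methoxycarbonyl)-1,3-dimethylcyclohexane-1-carboxylic acid | OC(=O)[C@@]1(C)CCC[C@](C)([C@@H]1CCC(=O)O)C(=O)OC | intermediate
7 | acyl imidazolide of the primary acid of 6 | OC(=O)[C@@]1(C)CCC[C@](C)([C@@H]1CCC(=O)n1ccnc1)C(=O)OC | intermediate (not isolated)
8 | (1S,2R,3R)-3-(methoxycarbonyl)-2-{3-[methoxy(methyl)amino]-3-oxopropyl}-1,3-dimethylcyclohexane-1-carboxylic acid | OC(=O)[C@@]1(C)CCC[C@](C)([C@@H]1CCC(=O)N(C)OC)C(=O)OC | intermediate
9 | bromomagnesium carboxylate of 8 in which the amide has become the C(CH3)(OMgBr)N(CH3)OCH3 hemiaminal, both epimers at that carbon | Br[Mg]OC(=O)[C@@]1(C)CCC[C@](C)([C@@H]1CCC(C)(O[Mg]Br)N(C)OC)C(=O)OC | intermediate (not isolated)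
10 | (1S,2S,3R)-3-formyl-1,3-dimethyl-2-(3-oxobutyl)cyclohexane-1-carboxylic acid | OC(=O)[C@@]1(C)CCC[C@](C)([C@@H]1CCC(C)=O)C=O | intermediate
11 | (1S,2S,3R)-3-[(4S)-6-methoxy-4-methyl-6-oxo-2-(phenylsulfonyl)hex-1-en-1-yl]-1,3-dimethyl-2-(3-oxobutyl)cyclohexane-1-carboxylic acid, E/Z mixture | OC(=O)[C@@]1(C)CCC[C@](C)([C@@H]1CCC(C)=O)C=C(S(=O)(=O)c1ccccc1)C[C@@H](C)CC(=O)OC | intermediate
12 | (4S,5S,8S,9S,10R)-8-hydroxy-15-methoxy-15-oxo-11-(phenylsulfonyl)labdan-18-oic acid, C11 epimers, C13 arranged as in 13 (13S by CIP because of the sulfone) | OC(=O)[C@@]1(C)CCC[C@]2(C)[C@@H]1CC[C@](C)(O)[C@H]2C(S(=O)(=O)c1ccccc1)C[C@@H](C)CC(=O)OC | intermediate (not isolated)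
13 | (4S,5S,8S,9S,10R,13R)-8-hydroxy-15-methoxy-15-oxolabdan-18-oic acid | OC(=O)[C@@]1(C)CCC[C@]2(C)[C@@H]1CC[C@](C)(O)[C@H]2CC[C@@H](C)CC(=O)OC | intermediate
14 | methyl (4S,5S,8S,9S,10R,13R)-8,18-dihydroxylabdan-15-oate | OC[C@@]1(C)CCC[C@]2(C)[C@@H]1CC[C@](C)(O)[C@H]2CC[C@@H](C)CC(=O)OC | intermediate (not isolated)
15 | (4S,5S,8S,9S,10R,13R)-8,18-dihydroxylabdan-15-oic acid | OC[C@@]1(C)CCC[C@]2(C)[C@@H]1CC[C@](C)(O)[C@H]2CC[C@@H](C)CC(=O)O | intermediate
16 | 3-methylbut-2-enoyl chloride | CC(C)=CC(=O)Cl | starting material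
17 | (4S,5S,8S,9S,10R,13R)-8-hydroxy-18-[(3-methylbut-2-enoyl)oxy]labdan-15-oic acid | CC(C)=CC(=O)OC[C@@]1(C)CCC[C@]2(C)[C@@H]1CC[C@](C)(O)[C@H]2CC[C@@H](C)CC(=O)O | target

**Step count**

Total steps: 9 (2 for the side-chain reagent, 7 on the main line). Longest linear sequence: 7 (steps 3 to 9, from 5).

**Steps most likely to fail**

Step 3. Benzylic oxidation at C7 can compete with ring cleavage and then leads to a chain one carbon short. The fallback sets out from 5 and comes back at 6; it activates ring C as a phenol and cleaves it with ozone. Friedel–Crafts acetylation (AcCl, AlCl3, CH2Cl2) gives methyl 12-acetyldehydroabietate F1. Baeyer–Villiger oxidation (mCPBA, CF3CO2H cat.) gives methyl 12-acetoxydehydroabietate F2. Methanolysis (K2CO3, MeOH) gives methyl 12-hydroxydehydroabietate F3. Ozonolysis of the phenol ring (O3, MeOH/CH2Cl2, −78 °C; then H2O2, HCO2H) gives 6.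

Step 5. The masked ketone may not survive the reduction, or the hindered ester may be under- or over-reduced in THF. The fallback sets out from 8 and comes back at 10; it replaces the in situ masking by a real protecting group. MeMgBr alone gives (1S,2R,3R)-3-(methoxycarbonyl)-1,3-dimethyl-2-(3-oxobutyl)cyclohexane-1-carboxylic acid F4. Ketalisation under non-equilibrating cold conditions ((Me3SiOCH2)2, Me3SiOTf cat., CH2Cl2, −78 °C) gives (1S,2R,3R)-3-(methoxycarbonyl)-1,3-dimethyl-2-[2-(2-methyl-1,3-dioxolan-2-yl)ethyl]cyclohexane-1-carboxylic acid F5. Reduction with i-Bu2AlH in CH2Cl2 at −78 °C gives (1S,2S,3R)-3-formyl-1,3-dimethyl-2-[2-(2-methyl-1,3-dioxolan-2-yl)ethyl]cyclohexane-1-carboxylic acid F6. Mild aqueous acid (1 M HCl, THF, rt) gives 10.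

Step 7. The ketyl has to attack a trisubstituted acceptor next to a quaternary carbon; the C8 configuration depends on the samarium alkoxide staying equatorial; the carbanions formed must be protonated before they reach the ester. The fallback sets out from 10 and comes back at 12; it closes ring B on an unsubstituted acceptor and attaches the side chain afterwards, which also avoids the congested olefination of step 6. Olefination of 10 with 3 itself (LiCl, DBU, MeCN) gives (1S,2S,3R)-1,3-dimethyl-2-(3-oxobutyl)-3-[(E)-2-(phenylsulfonyl)ethenyl]cyclohexane-1-carboxylic acid F7. SmI2/HMPA/MeOH at −78 °C, quenched cold, gives (4S,5S,8S,9S,10R)-8-hydroxy-11-(phenylsulfonyl)-12,13,14,15,16-pentanorlabdan-18-oic acid F8. Its trianion (LiN(i-Pr)2, 3.3 equiv, THF/DMPU, −78 to 0 °C) is alkylated at C11 with iodide 2 to give 12. Compound 12 is then desulfonylated in a separate operation (SmI2/HMPA/MeOH at rt, or Mg in MeOH) to 13.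

**Further compounds**

F1 | step 3 | methyl 12-acetylabieta-8,11,13-trien-18-oate | CC(C)c1cc2c(cc1C(C)=O)[C@]3(CCC[C@@]([C@@H]3CC2)(C)C(=O)OC)C
F2 | step 3 | methyl 12-acetoxyabieta-8,11,13-trien-18-oate | CC(C)c1cc2c(cc1OC(C)=O)[C@]3(CCC[C@@]([C@@H]3CC2)(C)C(=O)OC)C
F3 | step 3 | methyl 12-hydroxyabieta-8,11,13-trien-18-oate | CC(C)c1cc2c(cc1O)[C@]3(CCC[C@@]([C@@H]3CC2)(C)C(=O)OC)C
F4 | step 5 | (1S,2R,3R)-3-(methoxycarbonyl)-1,3-dimethyl-2-(3-oxobutyl)cyclohexane-1-carboxylic acid | OC(=O)[C@@]1(C)CCC[C@](C)([C@@H]1CCC(C)=O)C(=O)OC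
F5 | step 5 | (1S,2R,3R)-3-(methoxycarbonyl)-1,3-dimethyl-2-[2-(2-methyl-1,3-dioxolan-2-yl)ethyl]cyclohexane-1-carboxylic acid | OC(=O)[C@@]1(C)CCC[C@](C)([C@@H]1CCC2(C)OCCO2)C(=O)OC
F6 | step 5 | (1S,2S,3R)-3-formyl-1,3-dimethyl-2-[2-(2-methyl-1,3-dioxolan-2-yl)ethyl]cyclohexane-1-carboxylic acid | OC(=O)[C@@]1(C)CCC[C@](C)([C@@H]1CCC2(C)OCCO2)C=O
F7 | step 7 | (1S,2S,3R)-1,3-dimethyl-2-(3-oxobutyl)-3-[(E)-2-(phenylsulfonyl)ethenyl]cyclohexane-1-carboxylic acid | OC(=O)[C@@]1(C)CCC[C@](C)([C@@H]1CCC(C)=O)/C=C/S(=O)(=O)c1ccccc1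
F8 | step 7 | (4S,5S,8S,9S,10R)-8-hydroxy-11-(phenylsulfonyl)-12,13,14,15,16-pentanorlabdan-18-oic acid | OC(=O)[C@@]1(C)CCC[C@]2(C)[C@@H]1CC[C@](C)(O)[C@H]2CS(=O)(=O)c1ccccc1
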